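The numbers in the tables are calculated with made-up constants; noise was put on by code.

Late in Monday's run the complex with two exchanged was sinking, from 47.8% at 12.0 min to 40.0% at 40.0 min, and I had to say what a flask with less incoming ligand would give.

- Monday's: starting complex 0.80 M; incoming ligand 1.5 equiv; capture agent 0.24 M; run made earlier
- flask: starting complex 0.80 M; incoming ligand 1.00 equiv; capture agent 0.240 M; time 3.0 h

Monday's run (percent of the starting complex charged)

| time / min | complex with two exchanged / % |
|---|---|
| 5.00 | 41.8 |
| 12.0 | 47.8 |
| 25.0 | 44.9 |
| 40.0 | 40.0 |

(each reading ± 0.5 percentage points)

1. time up to 3.0 h at which complex with two exchanged stands highest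
2. the amount of complex with two exchanged, in percent of the starting complex charged, at that time

- what may be going on: starting complex + incoming ligand -> leaving ligand + complex with one exchanged; complex with one exchanged + incoming ligand -> leaving ligand + complex with two exchanged; complex with two exchanged + incoming ligand -> leaving ligand + complex with three exchanged; complex with one exchanged + capture agent -> trapped intermediate; incoming ligand -> decomposed reagent; complex with two exchanged <-> isomer of the product
- no earlier run changes the charge of incoming ligand; that part of a forecast is a guess

Each complex with two exchanged costs two ligands, so with incoming ligand as the limiting reagent I took the ceiling as the equivalents divided by two: 75.0% on Monday, 50.0% in the new flask. Monday's highest reading over its ceiling gave 0.637, and this is the harvest H, the share of the ceiling that stands at the peak. Carried to the new flask, H gave me 31.9%.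

One number was not enough, for H holds no clock. Taking the exchange rate as proportional to ligand, I stretched the time of Monday's highest reading to 0.300 h. The forecast said 27% at 0.5 h, lower and later than my figures, reasoning that “The rate falls as ligand drains, so the peak comes later than Monday's”.

The new flask peaked at 30.6% at 0.201 h.

    starting complex + incoming ligand → leaving ligand + complex with one exchanged (k = 0.00654 L mol⁻¹ s⁻¹)
    complex with one exchanged + incoming ligand → leaving ligand + complex with two exchanged (k = 0.0155 L mol⁻¹ s⁻¹)
    complex with two exchanged + incoming ligand → leaving ligand + complex with three exchanged (k = 0.00107 L mol⁻¹ s⁻¹)
    complex with one exchanged + capture agent → trapped intermediate (k = 0.00314 L mol⁻¹ s⁻¹)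
    incoming ligand → decomposed reagent (k = 1.51 × 10⁻⁴ s⁻¹)
    complex with two exchanged ⇌ isomer of the product (K = 27.0, k = 1.20 × 10⁻⁴ s⁻¹)

At that peak the new flask held 2.19% of its charge of incoming ligand, while 41.4% of the starting complex still stood. Its own harvest was 0.612. In a neighbouring flask, like this one but charged with 0.600 equiv, Monday's H gave 19.1%, and that flask reached 15.2%.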